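**Plan**

1. Retrosynthesis: the neopentyl ester C–O bond is cut last. Ring B of the left half is then opened at two bonds at once, C4–C4a (carbonyl–aryl) and C2–C3 (numbering of 2-alkyl-3-hydroxynaphthalene-1,4-dione). This removes the C3–C4 pair as an oxalyl unit and leaves an ortho-bromoaryl alkyl ketone, itself cut at Cα–Cβ into 2'-bromoacetophenone and monosilylated neopentyl glycol.
2. Enabling feature: ring B, written as its naphthalene-1,2,4-trione tautomer, holds a vicinal dicarbonyl (C3, C4) at the oxidation level of oxalic acid. It is flanked by the benzo carbon C4a and by C2, which is the enolizable α-carbon of the aryl ketone C1=O. An aryllithium/enolate C,C-dianion and a symmetrical oxalic diester can therefore close ring B in one event with no regiochemical question.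
3. Forward, left half: ketone assembly, annulation of ring B onto the bought benzene ring A, desilylation; the two halves are joined by esterification at the end.
4. Acid half: cut at C2=C3 (cross-metathesis with methacrolein, then oxidation) and at the C8 oxygen (deoxygenation of an epoxy alcohol), back to nerol.
5. Stereochemistry: the Z olefin of nerol fixes the cis relation of chain and ring methyl on the oxirane; Sharpless epoxidation with D-(−)-diethyl tartrate fixes the absolute configuration ((2S,3R) on the oxirane); the E enoate comes from the thermodynamic preference of the metathesis.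

Key step: step 3

Remark: the oxirane of the target is read as (2S,3R), with the pentenoate chain on C2 and the methyl on C3 cis on the ring, i.e. the epoxide of a (Z)-trisubstituted olefin; the route is built for this isomer.

**Route**

Step 1
Reactants: 1 2,2-dimethylpropane-1,3-diol
Product: 2 3-[(tert-butyldimethylsilyl)oxy]-2,2-dimethylpropan-1-ol
Conditions: NaH (1.0 equiv), THF, rt; then TBSCl (1.0 equiv), rt
Reagents that add atoms: tert-butyldimethylsilyl chloride, CC(C)(C)[Si](C)(C)Cl
Why: Monosilylation of a symmetrical diol through its sparingly soluble monosodium alkoxide, which should be silylated faster than it equilibrates to the dialkoxide.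

Step 2
Reactants: 2 3-[(tert-butyldimethylsilyl)oxy]-2,2-dimethylpropan-1-ol; 3 1-(2-bromophenyl)ethan-1-one
Product: 6 1-(2-bromophenyl)-5-[(tert-butyldimethylsilyl)oxy]-4,4-dimethylpentan-1-one, via silyloxy aldehyde 4 (not isolated), via enone 5 (not isolated)
Conditions: [Cp*IrCl2]2 (1 mol %), KOH (20 mol %), toluene, 110 °C
Reagents that add atoms: none
Why: Hydrogen-borrowing α-alkylation of an aryl methyl ketone with a primary alcohol, in which the iridium catalyst dehydrogenates 2 to the non-enolizable aldehyde 4, aldol condensation with 3 gives enone 5, and the iridium hydride returns the hydrogen to the C=C bond while the aryl bromide and the hindered silyl ether should stay untouched.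

Step 3
Reactants: 6 1-(2-bromophenyl)-5-[(tert-butyldimethylsilyl)oxy]-4,4-dimethylpentan-1-one; 7 diethyl oxalate
Product: 11 2-{3-[(tert-butyldimethylsilyl)oxy]-2,2-dimethylpropyl}-3-hydroxynaphthalene-1,4-dione, via bromoaryl potassium enolate 8 (not isolated), via lithioaryl potassium enolate 9 (not isolated), via aryl glyoxylate enolate 10 (not isolated)
Conditions: KH (1.1 equiv), THF, 0 °C → rt; t-BuLi (2.1 equiv), −78 °C; (CO2Et)2 (1.1 equiv), −78 → 0 °C; 1 M HCl work-up
Reagents that add atoms: none
Why: Proposed new method: the aryl C–Li of dianion 9 adds to one ester carbonyl of diethyl oxalate (bond C4–C4a, giving 10 directly or through its lithium hemiketal) and the tethered enolate carbon then attacks the second ester carbonyl in a Dieckmann-type Claisen acylation (bond C2–C3), after which loss of two ethoxides and deprotonation give the delocalized anion of the hydroxyquinone, so that both ring bonds arise from one addition of a symmetrical C2 dielectrophile to a 1,4-C,C-dinucleophile. The closest known reaction types are the Parham cycloacylation of aryllithiums on esters, the Claisen condensation of aryl ketone enolates with diethyl oxalate, the conversion of 2,2'-dilithiobiaryls into phenanthrene-9,10-diones with oxalic esters and, with reversed polarity, the Hauser–Kraus annulation. The one ring closed is the six-membered ring B, by a 6-(enolendo)-exo-trig acyl substitution of the enolate carbon on the pendant ester. No stereocentre is formed. The step needs chemoselectivity and ring-size control: the aryllithium should react first at −78 °C, the oxalate is symmetrical and ring A unsubstituted so only one constitution can result, and any reversible five-membered aldol addition of the enolate to the glyoxylate ketone of 10 should drain to ring B because only the six-membered trione can be deprotonated to a stable vinylogous carboxylate. The enolate also masks the ketone of 6 from tert-butyllithium, and near-stoichiometric oxalate at low temperature should limit intermolecular Claisen oligomers.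

Step 4
Reactants: 11 2-{3-[(tert-butyldimethylsilyl)oxy]-2,2-dimethylpropyl}-3-hydroxynaphthalene-1,4-dione
Product: 12 2-hydroxy-3-(3-hydroxy-2,2-dimethylpropyl)naphthalene-1,4-dione
Conditions: HF·pyridine, THF/pyridine, 0 °C → rt
Reagents that add atoms: none
Why: Fluoride cleavage of the primary silyl ether under pyridine-buffered conditions, chosen because strong acid would cyclodehydrate the hydroxypropyl hydroxyquinone to a pyranonaphthoquinone.

Step 5
Reactants: 13 nerol, (2Z)-3,7-dimethylocta-2,6-dien-1-ol
Product: 14 [(2R,3S)-3-methyl-3-(4-methylpent-3-en-1-yl)oxiran-2-yl]methanol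
Conditions: Ti(OiPr)4 (5 mol %), D-(−)-diethyl tartrate (6 mol %), t-BuOOH (anhydrous), 4 Å molecular sieves, CH2Cl2, −20 °C
Reagents that add atoms: tert-butyl hydroperoxide, CC(C)(C)OO
Why: Sharpless asymmetric epoxidation, in which the titanium tartrate complex delivers oxygen only to the allylic alcohol olefin and to one enantioface (D-(−)-tartrate giving the (2R,3S) epoxy alcohol), while the Z geometry of nerol sets the cis relation of the chain and the hydroxymethyl group on the ring.

Step 6
Reactants: 14 [(2R,3S)-3-methyl-3-(4-methylpent-3-en-1-yl)oxiran-2-yl]methanol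
Product: 15 [(2R,3S)-3-methyl-3-(4-methylpent-3-en-1-yl)oxiran-2-yl]methyl 4-methylbenzenesulfonate
Conditions: TsCl, Et3N, DMAP (cat.), CH2Cl2, 0 °C
Reagents that add atoms: 4-methylbenzenesulfonyl chloride, Cc1ccc(cc1)S(=O)(=O)Cl
Why: Standard sulfonylation of the primary alcohol, which leaves both oxirane stereocentres untouched.

Step 7
Reactants: 15 [(2R,3S)-3-methyl-3-(4-methylpent-3-en-1-yl)oxiran-2-yl]methyl 4-methylbenzenesulfonate
Product: 16 (2S,3R)-2,3-dimethyl-2-(4-methylpent-3-en-1-yl)oxirane
Conditions: NaBH4, DMSO, 45 °C
Reagents that add atoms: none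
Why: Hydride SN2 displacement of a primary tosylate in a dipolar aprotic solvent, to which the trisubstituted epoxide and the olefin should be inert, turns CH2OTs into the ring methyl without touching the stereocentres.

Step 8
Reactants: 16 (2S,3R)-2,3-dimethyl-2-(4-methylpent-3-en-1-yl)oxirane; 17 methacrolein (2-methylprop-2-enal)
Product: 18 (2E)-5-[(2S,3R)-2,3-dimethyloxiran-2-yl]-2-methylpent-2-enal
Conditions: methacrolein (10 equiv), second-generation Hoveyda–Grubbs catalyst (H2IMes)Cl2Ru=CH(2-iPrOC6H4) (5 mol %), CH2Cl2, 40 °C
Reagents that add atoms: none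
Why: Olefin cross-metathesis of an isopropylidene (prenyl-type) terminus with methacrolein, driven by loss of volatile isobutene and expected to give the thermodynamically preferred (E)-2-methyl enal, with the epoxide a spectator.

Step 9
Reactants: 18 (2E)-5-[(2S,3R)-2,3-dimethyloxiran-2-yl]-2-methylpent-2-enal
Product: 19 (2E)-5-[(2S,3R)-2,3-dimethyloxiran-2-yl]-2-methylpent-2-enoic acid
Conditions: NaClO2, NaH2PO4, 2-methyl-2-butene, t-BuOH/H2O, 0 °C → rt
Reagents that add atoms: sodium chlorite, [Na+].[O-]Cl=O
Why: Pinnick oxidation of the enal under phosphate buffer with a hypochlorite scavenger, mild enough that the olefin geometry and the trisubstituted epoxide should be retained.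

Step 10
Reactants: 19 (2E)-5-[(2S,3R)-2,3-dimethyloxiran-2-yl]-2-methylpent-2-enoic acid; 12 2-hydroxy-3-(3-hydroxy-2,2-dimethylpropyl)naphthalene-1,4-dione
Product: 21 3-(3-hydroxy-1,4-dioxo-1,4-dihydronaphthalen-2-yl)-2,2-dimethylpropyl (2E)-5-[(2S,3R)-2,3-dimethyloxiran-2-yl]-2-methylpent-2-enoate (the target), via acyl imidazolide 20 (not isolated)
Conditions: 19, 1,1'-carbonyldiimidazole (1.0 equiv), THF, rt; then 12, DBU (2.2 equiv), THF, 40 °C; pH 4 phosphate work-up
Reagents that add atoms: none
Why: Esterification through the acyl imidazolide with DBU promotion, in which the vinylogous-acid hydroxyl is held as a delocalized anion whose acylation by an imidazolide is uphill (its enol ester would be the better acyl donor), so the acyl group should end on the primary neopentyl oxygen, and the chloride-free non-acidic medium spares the epoxide.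

**Compound list**

1 | 2,2-dimethylpropane-1,3-diol | OCC(C)(C)CO | starting material
2 | 3-[(tert-butyldimethylsilyl)oxy]-2,2-dimethylpropan-1-ol | CC(C)(CO)CO[Si](C)(C)C(C)(C)C | intermediate
3 | 1-(2-bromophenyl)ethan-1-one | CC(=O)c1ccccc1Br | starting material
4 | 3-[(tert-butyldimethylsilyl)oxy]-2,2-dimethylpropanal | CC(C)(C=O)CO[Si](C)(C)C(C)(C)C | intermediate
5 | (2E)-1-(2-bromophenyl)-5-[(tert-butyldimethylsilyl)oxy]-4,4-dimethylpent-2-en-1-one | O=C(/C=C/C(C)(C)CO[Si](C)(C)C(C)(C)C)c1ccccc1Br | intermediate
6 | 1-(2-bromophenyl)-5-[(tert-butyldimethylsilyl)oxy]-4,4-dimethylpentan-1-one | O=C(CCC(C)(C)CO[Si](C)(C)C(C)(C)C)c1ccccc1Br | intermediate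
7 | diethyl oxalate | CCOC(=O)C(=O)OCC | starting material
8 | potassium (1Z)-1-(2-bromophenyl)-5-[(tert-butyldimethylsilyl)oxy]-4,4-dimethylpent-1-en-1-olate | [K]O/C(=C\CC(C)(C)CO[Si](C)(C)C(C)(C)C)c1ccccc1Br | intermediate
9 | potassium (1Z)-5-[(tert-butyldimethylsilyl)oxy]-1-(2-lithiophenyl)-4,4-dimethylpent-1-en-1-olate | [K]O/C(=C\CC(C)(C)CO[Si](C)(C)C(C)(C)C)c1ccccc1[Li] | intermediate
10 | ethyl 2-(2-{(1Z)-5-[(tert-butyldimethylsilyl)oxy]-4,4-dimethyl-1-(potassiooxy)pent-1-en-1-yl}phenyl)-2-oxoacetate | [K]O/C(=C\CC(C)(C)CO[Si](C)(C)C(C)(C)C)c1ccccc1C(=O)C(=O)OCC | intermediate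
11 | 2-{3-[(tert-butyldimethylsilyl)oxy]-2,2-dimethylpropyl}-3-hydroxynaphthalene-1,4-dione | CC(C)(CC1=C(O)C(=O)c2ccccc2C1=O)CO[Si](C)(C)C(C)(C)C | intermediate
12 | 2-hydroxy-3-(3-hydroxy-2,2-dimethylpropyl)naphthalene-1,4-dione | CC(C)(CO)CC1=C(O)C(=O)c2ccccc2C1=O | intermediate
13 | nerol, (2Z)-3,7-dimethylocta-2,6-dien-1-ol | CC(C)=CCC/C(C)=C\CO | starting material
14 | [(2R,3S)-3-methyl-3-(4-methylpent-3-en-1-yl)oxiran-2-yl]methanol | CC(C)=CCC[C@]1(C)O[C@@H]1CO | intermediate
15 | [(2R,3S)-3-methyl-3-(4-methylpent-3-en-1-yl)oxiran-2-yl]methyl 4-methylbenzenesulfonate | CC(C)=CCC[C@]1(C)O[C@@H]1COS(=O)(=O)c1ccc(C)cc1 | intermediate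
16 | (2S,3R)-2,3-dimethyl-2-(4-methylpent-3-en-1-yl)oxirane | CC(C)=CCC[C@]1(C)O[C@@H]1C | intermediate
17 | methacrolein (2-methylprop-2-enal) | CC(=C)C=O | starting material
18 | (2E)-5-[(2S,3R)-2,3-dimethyloxiran-2-yl]-2-methylpent-2-enal | C/C(=C\CC[C@]1(C)O[C@@H]1C)C=O | intermediate
19 | (2E)-5-[(2S,3R)-2,3-dimethyloxiran-2-yl]-2-methylpent-2-enoic acid | C/C(=C\CC[C@]1(C)O[C@@H]1C)C(=O)O | intermediate
20 | 1-{(2E)-5-[(2S,3R)-2,3-dimethyloxiran-2-yl]-2-methylpent-2-enoyl}-1H-imidazole | C/C(=C\CC[C@]1(C)O[C@@H]1C)C(=O)n1ccnc1 | intermediate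
21 | 3-(3-hydroxy-1,4-dioxo-1,4-dihydronaphthalen-2-yl)-2,2-dimethylpropyl (2E)-5-[(2S,3R)-2,3-dimethyloxiran-2-yl]-2-methylpent-2-enoate | C/C(=C\CC[C@]1(C)O[C@@H]1C)C(=O)OCC(C)(C)CC1=C(O)C(=O)c2ccccc2C1=O | target

**Count and risks**

Total steps: 10. Longest linear sequence: 6 steps (13 → 21, steps 5–10); the left half takes steps 1–4 and joins in step 10.

Step 3 (Proposed new method). What may go wrong: incomplete bromine–lithium exchange or protonation of the aryllithium, intermolecular Claisen oligomerization, or diversion into the five-membered aldol manifold. The fallback uses known chemistry and a different bond set; it sets out from 2 and comes back at 11. Swern oxidation of 2 gives 3-[(tert-butyldimethylsilyl)oxy]-2,2-dimethylpropanal 4, now isolated. An organocatalytic three-component reductive alkylation of commercial 2-hydroxynaphthalene-1,4-dione with 4 and Hantzsch ester (L-proline cat., CH2Cl2, rt) should then give 11 by Knoevenagel condensation to the quinone methide and conjugate hydride transfer. The route continues at step 4.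

Step 8. What may go wrong: slow productive metathesis between two hindered olefin partners, with catalyst decomposition before turnover or erosion of E selectivity. The fallback sets out from 16 and comes back at 18. Ozonolysis of the isopropylidene olefin (O3, CH2Cl2, −78 °C; PPh3) gives 3-[(2S,3R)-2,3-dimethyloxiran-2-yl]propanal F1. Wittig olefination of F1 with the stabilized ylide 2-(triphenylphosphoranylidene)propanal (toluene, 90 °C) should give the (E)-enal 18.

Step 10. What may go wrong: competing acylation at the vinylogous-acid oxygen, slow acyl transfer to the hindered neopentyl hydroxyl, or cyclization of the hydroxypropyl hydroxyquinone. The fallback changes the protecting-group strategy; it sets out from 11 and comes back at 21. O-Methylation (MeI, Ag2O, CH2Cl2) gives 2-{3-[(tert-butyldimethylsilyl)oxy]-2,2-dimethylpropyl}-3-methoxynaphthalene-1,4-dione F2. HF·pyridine gives 2-(3-hydroxy-2,2-dimethylpropyl)-3-methoxynaphthalene-1,4-dione F3. Steglich esterification with 19 (EDC·HCl, DMAP, CH2Cl2) gives 3-(3-methoxy-1,4-dioxo-1,4-dihydronaphthalen-2-yl)-2,2-dimethylpropyl (2E)-5-[(2S,3R)-2,3-dimethyloxiran-2-yl]-2-methylpent-2-enoate F4. Dilute LiOH (THF/H2O, 0 °C) should hydrolyse the vinylogous methyl ester faster than the hindered conjugated ester and give 21.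

**Further compounds**

F0 | step 3 | none | none
F1 | step 8 | 3-[(2S,3R)-2,3-dimethyloxiran-2-yl]propanal | O=CCC[C@]1(C)O[C@@H]1C
F2 | step 10 | 2-{3-[(tert-butyldimethylsilyl)oxy]-2,2-dimethylpropyl}-3-methoxynaphthalene-1,4-dione | CC(C)(CC1=C(OC)C(=O)c2ccccc2C1=O)CO[Si](C)(C)C(C)(C)C
F3 | step 10 | 2-(3-hydroxy-2,2-dimethylpropyl)-3-methoxynaphthalene-1,4-dione | CC(C)(CO)CC1=C(OC)C(=O)c2ccccc2C1=O
F4 | step 10 | 3-(3-methoxy-1,4-dioxo-1,4-dihydronaphthalen-2-yl)-2,2-dimethylpropyl (2E)-5-[(2S,3R)-2,3-dimethyloxiran-2-yl]-2-methylpent-2-enoate | C/C(=C\CC[C@]1(C)O[C@@H]1C)C(=O)OCC(C)(C)CC1=C(OC)C(=O)c2ccccc2C1=O
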